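**Retrosynthetic overview**

- The target comes from 4'-benzyloxy-5,7-dihydroxy-8,2',3'-trimethoxyflavone by methylation of O-7 and removal of the benzyl group.
- Feature: in ring A, C8 (with its methoxy group) is bonded to C8a and C5 to C4a, the two carbons shared with ring C. A 4-pyranone with CH2OMe on C-2 and CO2Me on C-3 therefore already holds C8, C8a, C4a, C5, O1 and the 8-methoxy oxygen, and only C6–C7, one acetate unit, is missing.
- Key disconnection: C7–C8 (Claisen acylation by methyl acetate) and C5–C6 (Dieckmann closure) lead back to the pyranone ester and methyl acetate. Ring A is formed last.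
- Ring C (the pyranone) is formed first, by C-acylation of methyl 4-methoxyacetoacetate with an arylpropioloyl chloride and 6-endo-dig closure of the enol oxygen onto the ynone.
- Ring B is purchased as 2,3,4-trihydroxybenzaldehyde (4-O-benzyl, 2,3-di-O-methyl) and homologated to the propiolic acid by Corey–Fuchs reaction and carboxylation.

Key step: step 7

Assumption: the target has no stereocentre; the enolisable intermediates 9 and 12 are written as keto tautomers although they are present in the flask as enol or enolate forms.

**Route**

Step 1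
Reactants: 1 2,3,4-trihydroxybenzaldehyde
Product: 2 4-(benzyloxy)-2,3-dihydroxybenzaldehyde
Conditions: BnBr (1.05 equiv), NaHCO3, NaI (cat.), DMF, 40 °C
Reagents that add atoms: benzyl bromide, BrCc1ccccc1
Why: Williamson etherification under weak-base control; the 4-hydroxyl, para to the formyl group, is the most acidic and the only one ionised by NaHCO3, while the 2-hydroxyl is held in a hydrogen bond to the aldehyde and the 3-hydroxyl is the least acidic, so one equivalent of benzyl bromide should give the 4-benzyl ether.

Step 2
Reactants: 2 4-(benzyloxy)-2,3-dihydroxybenzaldehyde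
Product: 3 4-(benzyloxy)-2,3-dimethoxybenzaldehyde
Conditions: MeI (3 equiv), K2CO3, DMF, 40 °C
Reagents that add atoms: iodomethane, CI
Why: Exhaustive Williamson O-methylation of the two remaining phenols, with the aldehyde and the benzyl ether inert to K2CO3 and MeI.

Step 3
Reactants: 3 4-(benzyloxy)-2,3-dimethoxybenzaldehyde
Product: 4 1-(benzyloxy)-4-(2,2-dibromoethenyl)-2,3-dimethoxybenzene
Conditions: CBr4, PPh3, CH2Cl2, 0 °C
Reagents that add atoms: carbon tetrabromide, BrC(Br)(Br)Br
Why: First stage of the Corey–Fuchs reaction, a Wittig olefination of the aldehyde by the ylide Ph3P=CBr2 made in the flask.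

Step 4
Reactants: 4 1-(benzyloxy)-4-(2,2-dibromoethenyl)-2,3-dimethoxybenzene
Product: 6 3-[4-(benzyloxy)-2,3-dimethoxyphenyl]prop-2-ynoic acid, via lithium acetylide 5 (not isolated)
Conditions: n-BuLi (2.2 equiv), THF, −78 °C; then CO2, −78 °C to rt; aq. HCl
Reagents that add atoms: carbon dioxide, O=C=O
Why: Second stage of the Corey–Fuchs reaction; elimination and bromine–lithium exchange should give the lithium acetylide, which is carboxylated by CO2 to the propiolic acid.

Step 5
Reactants: 6 3-[4-(benzyloxy)-2,3-dimethoxyphenyl]prop-2-ynoic acid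
Product: 7 3-[4-(benzyloxy)-2,3-dimethoxyphenyl]prop-2-ynoyl chloride
Conditions: (COCl)2, DMF (cat.), CH2Cl2, 0 °C to rt; concentrated and used crude
Reagents that add atoms: oxalyl chloride, O=C(Cl)C(=O)Cl
Why: Acid chloride formation under Vilsmeier catalysis at low temperature, mild enough for the alkyne and the benzyl ether.

Step 6
Reactants: 7 3-[4-(benzyloxy)-2,3-dimethoxyphenyl]prop-2-ynoyl chloride; 8 methyl 4-methoxy-3-oxobutanoate (methyl 4-methoxyacetoacetate)
Product: 10 methyl 6-[4-(benzyloxy)-2,3-dimethoxyphenyl]-2-(methoxymethyl)-4-oxo-4H-pyran-3-carboxylate, via alkynoyl ketoester 9 (not isolated)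
Conditions: MgCl2, pyridine, CH2Cl2, 0 °C to rt; aq. HCl; then p-TsOH·H2O (cat.), toluene, 60 °C
Reagents that add atoms: none
Why: C-acylation of the magnesium chelate of the β-keto ester by the alkynoyl chloride, then 6-endo-dig oxa-Michael addition of the ketone enol oxygen to the ynone, a known way to 4-pyranone-3-carboxylates; closure through the ketone enol and not the ester carbonyl places CH2OMe on C-2 and CO2Me on C-3.

Step 7
Reactants: 10 methyl 6-[4-(benzyloxy)-2,3-dimethoxyphenyl]-2-(methoxymethyl)-4-oxo-4H-pyran-3-carboxylate; 11 methyl acetate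
Product: 13 4'-(benzyloxy)-5,7-dihydroxy-8,2',3'-trimethoxyflavone, via methyl ketone 12 (not isolated)
Conditions: LiN(SiMe3)2 (1.05 equiv), THF, −78 °C; 11 (1.3 equiv), −78 to 0 °C; then LiN(i-Pr)2 (3 equiv), −78 to 0 °C; aq. HCl
Reagents that add atoms: none
Why: Proposed new method: LiN(SiMe3)2 should remove one proton of the 2-CH2OMe group of 10, made acidic in a vinylogous sense by both the C-4 carbonyl and the C-3 ester, and the γ-carbon of this dienolate should add to 11 in a Claisen acylation (C7–C8 bond) that is driven forward because the methoxide set free at once deprotonates the doubly activated CH(OMe)C(O)CH3 unit of 12; as every ester in the flask is a methyl ester, methoxide exchange changes nothing. LiN(i-Pr)2 should then take a methyl proton from this enolate, and the terminal carbon of the resulting 1,3-dianion should attack the neighbouring C-3 ester in a 6-exo-trig Dieckmann closure (C5–C6 bond), after which loss of methoxide and two enolisations aromatise ring A to the 5,7-diol. The closest known chemistry is the Claisen-then-Dieckmann sequence of lithiated ortho-toluates with esters (and the base-induced closure of 2-acetonylbenzoates) that gives 1,3-dihydroxynaphthalenes, together with the ester acylation of lithiated 2-methyl-4-pyranones; the sequence has not been run on a pyranone-3-carboxylate. No stereocentre is formed, the CH(OMe) centre of 12 being flattened as its enolate. The step needs closure through carbon and not through the ketone enolate oxygen (which would give a fused 2-pyranone) and an intact pyranone: the dianion is most nucleophilic at its terminal carbon, a lithium bridge between the enolate oxygen and the methoxy oxygen holds that carbon on the side of the ester, the second base is added only after 11 has been consumed so that little ester enolate forms, and the pyranone is shielded from nucleophiles as its electron-rich enolate at low temperature.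

Step 8
Reactants: 13 4'-(benzyloxy)-5,7-dihydroxy-8,2',3'-trimethoxyflavone
Product: 14 4'-(benzyloxy)-5-hydroxy-7,8,2',3'-tetramethoxyflavone
Conditions: MeI (1.2 equiv), K2CO3 (1.5 equiv), acetone, 40 °C
Reagents that add atoms: iodomethane, CI
Why: Selective Williamson methylation; the 7-hydroxyl, vinylogous to the C-4 carbonyl, is the acidic one, whereas the 5-hydroxyl is locked in a hydrogen bond to the carbonyl and should react far more slowly.

Step 9
Reactants: 14 4'-(benzyloxy)-5-hydroxy-7,8,2',3'-tetramethoxyflavone
Product: 15 5,4'-dihydroxy-7,8,2',3'-tetramethoxyflavone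
Conditions: H2 (1 atm), Pd/C, EtOAc–MeOH, rt
Reagents that add atoms: none
Why: Hydrogenolysis of the aryl benzyl ether over palladium on carbon, under which the chromone double bond and the methyl ethers should persist.

**Compound list**

1 | 2,3,4-trihydroxybenzaldehyde | O=Cc1ccc(O)c(O)c1O | starting material
2 | 4-(benzyloxy)-2,3-dihydroxybenzaldehyde | O=Cc1ccc(OCc2ccccc2)c(O)c1O | intermediate
3 | 4-(benzyloxy)-2,3-dimethoxybenzaldehyde | COc1c(C=O)ccc(OCc2ccccc2)c1OC | intermediate
4 | 1-(benzyloxy)-4-(2,2-dibromoethenyl)-2,3-dimethoxybenzene | COc1c(C=C(Br)Br)ccc(OCc2ccccc2)c1OC | intermediate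
5 | lithium 2-[4-(benzyloxy)-2,3-dimethoxyphenyl]ethynide (not isolated) | [Li]C#Cc1ccc(OCc2ccccc2)c(OC)c1OC | intermediate
6 | 3-[4-(benzyloxy)-2,3-dimethoxyphenyl]prop-2-ynoic acid | COc1c(C#CC(=O)O)ccc(OCc2ccccc2)c1OC | intermediate
7 | 3-[4-(benzyloxy)-2,3-dimethoxyphenyl]prop-2-ynoyl chloride | COc1c(C#CC(=O)Cl)ccc(OCc2ccccc2)c1OC | intermediate
8 | methyl 4-methoxy-3-oxobutanoate | COCC(=O)CC(=O)OC | starting material
9 | methyl 2-{3-[4-(benzyloxy)-2,3-dimethoxyphenyl]prop-2-ynoyl}-4-methoxy-3-oxobutanoate (not isolated; enolised) | COCC(=O)C(C(=O)OC)C(=O)C#Cc1ccc(OCc2ccccc2)c(OC)c1OC | intermediate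
10 | methyl 6-[4-(benzyloxy)-2,3-dimethoxyphenyl]-2-(methoxymethyl)-4-oxo-4H-pyran-3-carboxylate | COCc1oc(-c2ccc(OCc3ccccc3)c(OC)c2OC)cc(=O)c1C(=O)OC | intermediate
11 | methyl acetate | COC(C)=O | starting material
12 | methyl 6-[4-(benzyloxy)-2,3-dimethoxyphenyl]-2-(1-methoxy-2-oxopropyl)-4-oxo-4H-pyran-3-carboxylate (not isolated; racemic, present as its lithium enolate) | COC(C(C)=O)c1oc(-c2ccc(OCc3ccccc3)c(OC)c2OC)cc(=O)c1C(=O)OC | intermediate
13 | 4'-(benzyloxy)-5,7-dihydroxy-8,2',3'-trimethoxyflavone | COc1c(O)cc(O)c2c(=O)cc(-c3ccc(OCc4ccccc4)c(OC)c3OC)oc12 | intermediate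
14 | 4'-(benzyloxy)-5-hydroxy-7,8,2',3'-tetramethoxyflavone | COc1cc(O)c2c(=O)cc(-c3ccc(OCc4ccccc4)c(OC)c3OC)oc2c1OC | intermediate
15 | 5,4'-dihydroxy-7,8,2',3'-tetramethoxyflavone | COc1cc(O)c2c(=O)cc(-c3ccc(O)c(OC)c3OC)oc2c1OC | target

**Step count**

Total: 9 steps. Longest linear sequence: 9 steps (1 to 15); 8 and 11 enter as purchased materials.

**Steps most likely to fail**

1. Step 7. The stabilised dienolate of 10 may add too slowly to methyl acetate, so that proton transfer and self-condensation of the ester use up the base. The ketone enolate may also close through oxygen onto the ester, or the pyranone may be opened by methoxide. The fallback uses known chemistry; it sets out from aldehyde 3 and comes back to the route at the target 15. Claisen–Schmidt condensation of 3 with 2'-hydroxy-3',4',6'-trimethoxyacetophenone F1 (a known acetophenone, taken as purchased; KOH, EtOH, rt) should give (E)-3-[4-(benzyloxy)-2,3-dimethoxyphenyl]-1-(2-hydroxy-3,4,6-trimethoxyphenyl)prop-2-en-1-one F2. Oxidative cyclisation with catalytic iodine in DMSO at about 130 °C should give 4'-(benzyloxy)-5,7,8,2',3'-pentamethoxyflavone F3, in which the 2'-hydroxyl next to the 3'-methoxy group of F1 fixes the 5,7,8 pattern. BCl3 with pentamethylbenzene in CH2Cl2 (−78 to 0 °C) should then cleave the carbonyl-chelated 5-O-methyl group and the benzyl ether together and give 15, so steps 8 and 9 are not needed.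

2. Step 6. The very electrophilic alkynoyl chloride may be lost to conjugate addition of pyridine or chloride, or the enolate may be acylated on oxygen, before the tricarbonyl compound can form and cyclise. The fallback reverses the roles of the two acylation partners; it sets out from dibromoalkene 4 and comes back at pyranone 10. The acetylide 5 (n-BuLi, THF, −78 °C) is quenched with methyl chloroformate to give methyl 3-[4-(benzyloxy)-2,3-dimethoxyphenyl]prop-2-ynoate F4. Crossed Claisen condensation with the lithium enolate of methyl acetate 11 (LiN(i-Pr)2, THF, −78 °C, two equivalents of enolate) should give methyl 5-[4-(benzyloxy)-2,3-dimethoxyphenyl]-3-oxopent-4-ynoate F5. Its magnesium chelate (MgCl2, pyridine, CH2Cl2) is then C-acylated by methoxyacetyl chloride, a simple saturated acid chloride, to the same tricarbonyl compound 9, which is cyclised to 10 as in step 6.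

3. Step 8. Site selectivity may erode, with the chelated 5-hydroxyl also alkylated once the 7-ether has formed, giving mixtures that are hard to separate. The fallback replaces selective alkylation by exhaustive alkylation and chelation-controlled dealkylation; it sets out from 13 and comes back at 15. Methylation of both hydroxyls (excess MeI, K2CO3, DMF, 60 °C) should give 4'-(benzyloxy)-5,7,8,2',3'-pentamethoxyflavone F6 (the same structure as F3). BCl3 with pentamethylbenzene in CH2Cl2 (−78 to 0 °C) should then remove the 5-O-methyl group and the benzyl group and give 15, which also replaces step 9.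

**Further compounds**

F1 | step 7 | 2'-hydroxy-3',4',6'-trimethoxyacetophenone | CC(=O)c1c(O)c(OC)c(OC)cc1OC
F2 | step 7 | (E)-3-[4-(benzyloxy)-2,3-dimethoxyphenyl]-1-(2-hydroxy-3,4,6-trimethoxyphenyl)prop-2-en-1-one | COc1cc(OC)c(C(=O)/C=C/c2ccc(OCc3ccccc3)c(OC)c2OC)c(O)c1OC
F3 | step 7 | 4'-(benzyloxy)-5,7,8,2',3'-pentamethoxyflavone | COc1cc(OC)c2c(=O)cc(-c3ccc(OCc4ccccc4)c(OC)c3OC)oc2c1OC
F4 | step 6 | methyl 3-[4-(benzyloxy)-2,3-dimethoxyphenyl]prop-2-ynoate | COC(=O)C#Cc1ccc(OCc2ccccc2)c(OC)c1OC
F5 | step 6 | methyl 5-[4-(benzyloxy)-2,3-dimethoxyphenyl]-3-oxopent-4-ynoate | COC(=O)CC(=O)C#Cc1ccc(OCc2ccccc2)c(OC)c1OC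
F6 | step 8 | 4'-(benzyloxy)-5,7,8,2',3'-pentamethoxyflavone | COc1cc(OC)c2c(=O)cc(-c3ccc(OCc4ccccc4)c(OC)c3OC)oc2c1OC
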